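Count the coupling partner first.

the same everywhere: starting material 0.050 M; coupling partner 0.0475 M

| run | protic impurity | free catalyst | temperature | remark | time |
|---|---|---|---|---|---|
| Sunday's | 2.5 mM | 3.5 mM | 55 °C | run made earlier |  |
| Monday's | 2.5 mM | 5.5 mM | 90 °C | run made earlier |  |
| birch | 2.50 mM | 2.5 mM | 90 °C |  | 20 min |
| maple | 2.50 mM | 2.5 mM | 60 °C |  | 20 min |
| cedar | 2.50 mM | 2.5 mM | 120 °C |  | 20 min |

| run | time / min | target / % | starting material / % |
|---|---|---|---|
| Sunday's | 12.0 | 14 | 81 |
| Sunday's | 25.0 | 23 | 75 |
| Sunday's | 60.0 | 38 | 51 |
| Sunday's | 150 | 57 | 33 |
| Monday's | 6.00 | 28 | 60 |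
| Monday's | 12.0 | 38 | 43 |
| Monday's | 20.0 | 39 | 38 |
| Monday's | 25.0 | 44 | 35 |

(each reading ± 1.5 percentage points)

* the flask that comes out highest in amount of target, in percent of the starting material charged, or "all alike" when all lie within 1.5 percentage points (birch / maple / cedar / all alike)
* target at the end, in percent of the starting material charged, birch
* target at the end, in percent of the starting material charged, maple
* target at the end, in percent of the starting material charged, cedar

- the analysis behind the earlier runs scatters by 1.5 percentage points, standard deviation
- steps that have been proposed: starting material + coupling partner <-> target; starting material + coupling partner <-> isomer of the product; target + free catalyst <-> isomer of the product + free catalyst; free catalyst -> spent catalyst; starting material + protic impurity -> quenched substrate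

The proposed steps: starting material and coupling partner join reversibly to target or to isomer of the product, free catalyst interconverts target and isomer and decays to spent catalyst, and protic impurity quenches starting material.

Birch, maple and cedar hold 0.0475 M of coupling partner and 0.050 M of starting material, and the impurity can take 2.50 mM of the latter. That leaves 0.0475 M on each side, so the two stand level and either is the limiting reagent. Call this amount the coupling room: target, isomer and unreacted starting material share 95.0 % of the charge once the quench is over.

Now the ladder, fastest rung first.

The quench: in Sunday's run at 12.0 min, target and starting material leave 5 percentage points missing, shared by quenched substrate and isomer, while the impurity can take 5.00 % of the charge.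

The coupling: for level partners reacting one way, half-time is time times what is left over what is used. Monday's first reading gives 10.3 min at 90 °C, and Sunday's 60.0 min reading gives a longer 69.5 min at 55 °C.

The isomer: the room minus the last readings gives 5.00 % on Sunday and 16.0 % on Monday. Isomer per target thus reads 0.0877 and 0.364, from two runs that differ in temperature, free catalyst and time.

My reckoning: maple near Sunday's 23 %, birch near Monday's 39 %, and cedar below birch.

The forecast also names birch, with 48 % for birch, 25 % for maple and 32 % for cedar. Its birch figure stands above mine: “Isomerisation scales with catalyst, so I halve it for birch.”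

The flasks give 40.2 % for birch, 23.5 % for maple and 2.04 % for cedar, so birch is highest.

    starting material + coupling partner ⇌ target (K = 64.0 M⁻¹, k = 1.90 M⁻¹ min⁻¹, Ea = 56.0 kJ mol⁻¹, ΔH = −80.0 kJ mol⁻¹)
    starting material + coupling partner ⇌ isomer of the product (K = 6100 M⁻¹, k = 0.550 M⁻¹ min⁻¹, Ea = 86.0 kJ mol⁻¹, ΔH = −56.0 kJ mol⁻¹)
    target + free catalyst ⇌ isomer of the product + free catalyst, rate k3*[free catalyst]*[target] forward; the back reaction follows from the equilibrium constant (k = 1.20 M⁻¹ min⁻¹, Ea = 52.0 kJ mol⁻¹)
    free catalyst → spent catalyst (k = 0.650 min⁻¹, Ea = 92.0 kJ mol⁻¹)
    starting material + protic impurity → quenched substrate (k = 15.0 M⁻¹ min⁻¹, Ea = 52.0 kJ mol⁻¹)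
    (constants at 90 °C)

In cedar, free catalyst had done half of its decay in 0.104 min, long before the 10.0 min state, where it stood at 0 % of its charge with target 5.07 % and isomer 57.6 %. At 20.0 min, target 2.04 %, isomer 71.9 % and starting material 21.1 % fill the room's 95.0 %. Cedar's neighbour, charged with 0.12 M of starting material, has the coupling partner as its limit, a room of 39.6 % of its charge; it holds target 0.471 % and isomer 38.4 %, with 1.76 % of the coupling partner's own charge left.

(The data were generated by integration from invented constants; scatter was added.)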